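The readings come from a simulation for substances that don't exist.

The pitfall in planning this flask is to count one chain for each pre-initiator charged. Take instead the impurity as cancelling pre-initiator one for one, with equal charges as the zero of the scale: the flask then has 3.90 mM of surplus S, meaning pre-initiator charged minus impurity charged, the stoichiometric excess. This is an assumption, since the earlier runs show no chain count.

| flask | free monomer | pre-initiator | impurity | remark | time |
|---|---|---|---|---|---|
| spring | 1.4 M | 7 mM | 1.6 mM | run made earlier |  |
| dusk | 1.4 M | 7 mM | 6.2 mM | run made earlier |  |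
| winter | 2.8 M | 7 mM | 3.1 mM | run made earlier |  |
| flask | 1.4 M | 7.0 mM | 3.1 mM |  | 12 h |

| run | time / h | monomer in chains / % | free monomer / % |
|---|---|---|---|
| spring | 2.00 | 9 | 91 |
| spring | 4.00 | 20 | 77 |
| spring | 6.00 | 40 | 58 |
| spring | 8.00 | 48 | 47 |
| spring | 10.0 | 60 | 42 |
| spring | 12.0 | 73 | 32 |
| spring | 15.0 | 76 | 24 |
| dusk | 0.833 | 2 | 98 |
| dusk | 2.00 | 2 | 97 |
| dusk | 4.00 | 13 | 91 |
| dusk | 6.00 | 16 | 82 |
| dusk | 8.00 | 23 | 77 |
| dusk | 12.0 | 34 | 64 |
| dusk | 15.0 | 46 | 54 |
| winter | 3.00 | 17 | 85 |
| winter | 6.00 | 34 | 64 |
| winter | 8.00 | 49 | 51 |
| winter | 12.0 | 66 | 32 |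
| winter | 15.0 | 76 | 26 |

(readings scatter by 1.5 percentage points)

- the average divides the monomer in chains by the number of chains begun, living and dead together
- the numbers in the tables scatter by 1.5 percentage points (one standard deviation)
- the earlier runs do not show the number of chains; that part of a forecast is a guess

- average number of monomer units in a chain (chains begun, living or dead) at 12 h
- part of the free monomer that has reacted at 12 h

You must decide whether to charge the flask as drawn up. S is 5.40 mM in spring and 0.800 mM in dusk, and at 12.0 h their free monomer reads 32% and 64%. The flask's S is smaller than spring's and larger than dusk's, so leave the charge alone: the reading at 12 h is then an interpolation. Linear in S, free monomer comes to 42.4%, so you commit to c = 57.6%. With chains equal to S, dp = c·[M]₀/S = 207, where [M]₀ is the free monomer charged. But winter, with the flask's S and twice the monomer, reads 32% at 12.0 h, less than the line's 42.4%, so the line, drawn through spring and dusk at 1.4 M of free monomer, does not carry over to winter.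

The forecast gave dp 190 (105 to 280) and c 54% (49% to 59%), with the words “Chains begun are a guess”. The flask gives dp 207 and c 58.6%.

    initiator + impurity → spent initiator (k = 17700 /M/h)
    free monomer + living end → monomer in chains + living end, rate k2*[living end]*[free monomer] (k = 28.8 /M/h)
    free monomer + initiator → living end + monomer in chains (k = 15.6 /M/h)
    monomer in chains + living end → free monomer + living end, rate k4*[living end] as long as [monomer in chains] is above zero (k = 4.85 /h)
    pre-initiator → initiator (k = 0.533 /h)

At 12.0 h the flask holds 0.00397 M of living end, and c·[M]₀/S gives 210. It has not come to rest, with free monomer at 41.4%. The neighbour flask read at 30 h gives c 84.2% and dp 296, where c·[M]₀/S gives 302. Ten times the time brings c to 88.0% and dp to 309, with living end at 0.00398 M. Free monomer then reads 12.0%, and k4/k2 of the scheme, as a share of the charge, is 12.0%.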